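The earlier runs and the new flask were generated by integration with made-up constants; noise was put on by code.

Target at 8.0 h was what I had to foretell, in flasks that differ by their charge of substrate.

| flask | substrate | remark | time |
|---|---|---|---|
| teal | 0.034 M | run made earlier |  |
| grey | 0.071 M | run made earlier |  |
| south-west | 0.050 M |  | 8.0 h |
| west | 0.10 M |  | 8.0 h |
| north-east | 0.012 M |  | 8.0 h |
| south | 0.025 M |  | 8.0 h |
| south-east | 0.015 M |  | 8.0 h |

| run | time / h | target / % |
|---|---|---|
| teal | 0.333 | 15 |
| teal | 1.00 | 46 |
| teal | 2.00 | 61 |
| teal | 3.00 | 59 |
| teal | 4.00 | 61 |
| grey | 0.333 | 18 |
| grey | 0.667 | 33 |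
| grey | 1.00 | 46 |
| grey | 2.00 | 64 |
| grey | 4.00 | 68 |

(readings scatter by 2 percentage points)

- a reading or a percentage of target counts all its forms, free or not

* the flasks by amount of target, in percent of the substrate charged, highest first, at 8.0 h (south-west / west / north-east / south / south-east)
* the amount of target, in percent of the substrate charged of the flask you put first, at 8.0 h
* the amount of target, in percent of the substrate charged of the flask you put last, at 8.0 h

Both runs read 46% at 1.00 h, so early on the percentage showed no effect of the charge. I turned the question round: for a small charge to keep up with a large one, the last readings of the two runs, at 4.00 h, would have to agree within their scatter. They stood 7 percentage points apart, which is 2.47 standard deviations of a difference.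

I therefore assumed that one molecule's forks send a fixed share of any charge to target, the ceiling, and that a fixed molar amount is then lost each hour. The gap, divided by the difference of the reciprocal charges and by the time, gave 1.14 mM h⁻¹. This is the drain, the molar amount of target lost per hour whatever the charge, a zero-order loss. The percentage is then the ceiling minus drain times time over charge, and the ceiling came to 74.4%.

The order thus follows the charge, with west first and north-east last. West came to 65.3%, and north-east to −1.68%, which is nil within the scatter. But the teal run read 61% at 2.00 h and 61% at 4.00 h, where the drain should have taken 6.7 points. So I also reckoned with a gap one standard deviation smaller, a drain of 0.680 mM h⁻¹, which put north-east at 23.6%.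

The forecast gave the same order, west > south-west > south > south-east > north-east, but higher amounts than mine, 72% (68% to 78%) and 50% (42% to 56%), holding that “By 8 h every flask should be at equilibrium”.

The flasks gave west > south-west > south > south-east > north-east, with west at 64.6% and north-east at 24.8%.

    substrate → intermediate (k = 4.60 × 10⁻⁴ s⁻¹)
    intermediate ⇌ target (K = 11.0, k = 0.00280 s⁻¹)
    intermediate ⇌ isomer of the product (K = 2.30, k = 0.00160 s⁻¹)
    intermediate → side product (k = 1.90 × 10⁻⁴ s⁻¹)
    crystals ⇌ target, rate k5*(cs5 - [target]) while solid is left; crystals form when [target] > cs5 (solubility = 2.50 mM, k = 0.00530 s⁻¹)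
    intermediate → decomposed reagent (k = 9.50 × 10⁻⁴ s⁻¹)

The same reckoning on west and north-east gave a drain of 0.678 mM h⁻¹, less than the 1.14 mM h⁻¹ I had read and close to the lower 0.680 mM h⁻¹, with a ceiling of 70.0%. I carried both to west read at 30 h, the time being the one setting changed. The drain took 20 points off the ceiling and left 49.6%. That flask stood at 50.2%, with 47.7% of its charge as crystals.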